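(All runs are simulated with made-up constants, and the scatter is random.)

The easy step was the mirror: Jo and Wy start equal, so I took equal losses as the zero of my scale and read any gap as the work of single-handed Ji.

- north: Jo 0.020 M; Wy 0.020 M; Uj 1.2 equiv; Ji 15 mol%; the very flask that is asked about, followed so far
- flask: Jo 0.020 M; Uj 1.20 equiv; Ji 15 mol%; Wy 0.020 M; time 5.0 h

If Ji simply took up Jo and Wy evenly, each would lose the even share, the Ji charged split equally over both and counted in percent of the two together: 3.75%.

- north (time / min: Jo / %, Wy / %): 1.50: 48.2, 47.0; 5.00: 47.1, 45.4; 8.00: 47.0, 46.1; 12.0: 45.0, 46.7; 20.0: 44.0, 45.7; 25.0: 44.2, 46.3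

(readings scatter by 0.5 percentage points)

- Ji is single-handed; Jo and Wy are mirror images of each other, charged as a racemate, each of them at the stated concentration
- the earlier runs were read with a standard deviation of 0.5 percentage points
- an excess is the difference of the two amounts in percent of their sum
- an excess is below zero if the other one leads

In the north flask, Wy averaged 46.2%, a loss of 3.8 percentage points, and showed no readable trend, so I gave it the even share and no more. But Jo read 44.1% around 22.5 min, which is 2.1 points past its even share, and I took that excess as turnover into Gu. Kept at that pace to 5.0 h, it makes 28.7%, so my own reckoning was c near 36.2% and eS near 45.0%, with Gu far ahead of Ky.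

* part of the Jo and Wy charged together that has reacted at 5.0 h
* excess of Gu over Ky in the product at 5.0 h
* excess of Wy over Jo among what is left of the two at 5.0 h

The forecast, lower than my reckoning on c and eS, saw “a fast burst, from binding or a short-lived catalyst form, followed by slow Jo-selective turnover” and gave c 25% (10% to 42%), eP 63% (15% to 85%) and eS 20% (1% to 50%).

The flask gave c 34.4%, eP 95.4% and eS 42.2%.

    Ji + Jo ⇌ Qi (K = 1410 L mol⁻¹, k = 14.5 L mol⁻¹ min⁻¹)
    Ji + Wy ⇌ Qe (K = 220 L mol⁻¹, k = 28.8 L mol⁻¹ min⁻¹)
    Uj + Qi → Ji + Gu (k = 2.63 L mol⁻¹ min⁻¹)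
    Uj + Qe → Ji + Ky (k = 0.0611 L mol⁻¹ min⁻¹)
    Uj → Ju (k = 0.00272 min⁻¹)
    2 Ji → Lx (k = 1.29 L mol⁻¹ min⁻¹)
    Uj + Ji → Vo (k = 0.124 L mol⁻¹ min⁻¹)

In the asked flask at 5.00 h, 38% of the charged Jo stood unbound, less than the 93% of the Wy. The even share put Wy at 46.2% in that flask, and Wy stood at 46.6%, with 36.3% of the catalyst charged as Qe against 47.6% as Qi, so the split was not even. With 3.8 mol% of Ji in the neighbour flask, the even share is 0.950%, which puts Wy at 49.0%, and Wy stood at 49.2%.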